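**Plan** (chromene numbering: O1, C2, C3, C4, C4a, C5 to C8, C8a)

- Retrosynthetic cuts, in order: C4–C4a of the pyran ring (back to an open 2-methylbut-3-yn-2-yl enol ether on O1); then C5–CH2 of the prenyl group (back to a flat 2-acylresorcinol); then O1–C(propargyl), C8a–O1 and C7–C(=O).
- Forward: the carbocycle is the ring of 4-methylresorcinol throughout. C7 is acylated by directed ortho-lithiation, O1 is placed on C8a by bromination/borylation/oxidation and then propargylated, the ring is dearomatised by prenylation at C5, and the pyran ring is closed last.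
- Enabling feature: once C5 is sp3, O1–C8a=C4a–H is an isolated enol ether, and with its tertiary propargyl group it is a 3-oxa-1,5-enyne. A [3,3] shift joins C4 to C4a with no loss of aromaticity and uncovers the C8a carbonyl next to the C8 enol; the resulting O=C8a–C4a=C4–C3=C2 oxatriene closes to the 2H-pyran.
- Stereochemistry: the only stereocenter, C5 (S), is set in the dearomatising step by a zerovalent-palladium/Trost-ligand allylic alkylation that distinguishes the two faces of the planar phenolate. No later step breaks a bond at C5.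

Key step: step 9

Remark on the chemistry: the sense of induction of the Trost ligand in step 8 cannot be assigned with confidence for this nucleophile; the (R,R) ligand is written and its antipode is used if the first run gives the (5R) series. Compounds 14 to 17 are drawn as the 6-keto/8-enol tautomer.

**Step 1**
Reactants: 1 4-methylbenzene-1,3-diol
Product: 2 2,4-bis(methoxymethoxy)-1-methylbenzene
Conditions: NaH, MOMCl, DMF, 0 °C to rt
Reagents that add atoms: chloromethyl methyl ether, COCCl
Why: Williamson-type O-alkylation of both phenoxides gives the bis(methoxymethyl) ether, which masks the phenols and supplies the two directing groups for the next step.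

**Step 2**
Reactants: 2 2,4-bis(methoxymethoxy)-1-methylbenzene; 3 N-methoxy-N-methyl-3-phenylpropanamide
Product: 5 1-[2,6-bis(methoxymethoxy)-3-methylphenyl]-3-phenylpropan-1-one, via aryllithium 4 (not isolated)
Conditions: n-BuLi, TMEDA, THF, 0 °C; then 3, −78 °C to 0 °C; aq. NH4Cl
Reagents that add atoms: N-methoxy-N-methyl-3-phenylpropanamide (3), CON(C)C(=O)CCc1ccccc1 (n-butyllithium, [Li]CCCC, supplies only the lithium of 4)
Why: Directed ortho-metalation removes the ring hydrogen flanked by the two OMOM groups, and Weinreb ketone synthesis on aryllithium 4 stops at the ketone because the N-methoxy-N-methyl tetrahedral chelate survives until the quench.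

**Step 3**
Reactants: 5 1-[2,6-bis(methoxymethoxy)-3-methylphenyl]-3-phenylpropan-1-one
Product: 6 1-[3-bromo-2,6-bis(methoxymethoxy)-5-methylphenyl]-3-phenylpropan-1-one
Conditions: NBS, MeCN, 0 °C to rt, dark
Reagents that add atoms: N-bromosuccinimide, O=C1CCC(=O)N1Br
Why: Electrophilic aromatic bromination should go to the one free position that is ortho to one OMOM and para to the other (the future C8a), since the other free position is meta to both oxygens and the phenylpropyl ring is unactivated.

**Step 4**
Reactants: 6 1-[3-bromo-2,6-bis(methoxymethoxy)-5-methylphenyl]-3-phenylpropan-1-one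
Product: 8 1-[3-hydroxy-2,6-bis(methoxymethoxy)-5-methylphenyl]-3-phenylpropan-1-one, via pinacol boronate 7 (not isolated)
Conditions: B2pin2, Pd(dppf)Cl2·CH2Cl2 (cat.), KOAc, 1,4-dioxane, 90 °C; then 30% aq. H2O2, aq. NaOH, THF, 0 °C
Reagents that add atoms: hydrogen peroxide, OO (the phenol oxygen); bis(pinacolato)diboron, CC1(C)OB(OC1(C)C)B1OC(C)(C)C(C)(C)O1 (boron of 7 only)
Why: Miyaura borylation (oxidative addition to zerovalent palladium, acetate-assisted transmetalation) followed by peroxide-induced aryl migration from boron to oxygen converts C–Br into C–OH under conditions that the MOM ethers and the hindered ketone should tolerate.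

**Step 5**
Reactants: 8 1-[3-hydroxy-2,6-bis(methoxymethoxy)-5-methylphenyl]-3-phenylpropan-1-one; 9 3-chloro-3-methylbut-1-yne
Product: 10 1-[2,6-bis(methoxymethoxy)-3-methyl-5-[(2-methylbut-3-yn-2-yl)oxy]phenyl]-3-phenylpropan-1-one
Conditions: 9, DBU, CuCl2·2H2O (cat.), MeCN, 0 °C
Reagents that add atoms: 3-chloro-3-methylbut-1-yne (9), CC(C)(Cl)C#C
Why: Copper-catalysed propargylic etherification (ionisation of the tertiary chloride through a copper acetylide/allenylidene, then O-attack) puts the 1,1-dimethylpropargyl group on the only free phenol.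

**Step 6**
Reactants: 10 1-[2,6-bis(methoxymethoxy)-3-methyl-5-[(2-methylbut-3-yn-2-yl)oxy]phenyl]-3-phenylpropan-1-one
Product: 11 1-[2,6-dihydroxy-3-methyl-5-[(2-methylbut-3-yn-2-yl)oxy]phenyl]-3-phenylpropan-1-one
Conditions: HCl (1.25 M in MeOH), THF, 25–40 °C, under argon
Reagents that add atoms: none
Why: Acid-catalysed transacetalisation to methanol removes both MOM groups, which are ortho to the ketone and therefore labile, while the tertiary propargylic aryl ether should survive because its cation is far less stabilised than the MOM oxocarbenium ion.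

**Step 7**
Reactants: 12 3-methylbut-2-en-1-ol
Product: 13 tert-butyl 3-methylbut-2-en-1-yl carbonate
Conditions: Boc2O, DMAP (cat.), CH2Cl2, 0 °C to rt
Reagents that add atoms: di-tert-butyl dicarbonate, CC(C)(C)OC(=O)OC(=O)OC(C)(C)C
Why: DMAP-catalysed acyl transfer to the primary allylic alcohol gives the mixed carbonate, which serves as a base-free π-allyl precursor.

**Step 8**
Reactants: 11 1-[2,6-dihydroxy-3-methyl-5-[(2-methylbut-3-yn-2-yl)oxy]phenyl]-3-phenylpropan-1-one; 13 tert-butyl 3-methylbut-2-en-1-yl carbonate
Product: 14 (6S)-3-hydroxy-6-methyl-6-(3-methylbut-2-en-1-yl)-4-[(2-methylbut-3-yn-2-yl)oxy]-2-(3-phenylpropanoyl)cyclohexa-2,4-dien-1-one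
Conditions: 13, Pd2(dba)3·CHCl3 (2.5 mol %), (R,R)-DACH-phenyl Trost ligand (7.5 mol %), degassed 1,4-dioxane, rt
Reagents that add atoms: tert-butyl 3-methylbut-2-en-1-yl carbonate (13), CC(C)=CCOC(=O)OC(C)(C)C
Why: In this Tsuji–Trost asymmetric allylic alkylation run as a dearomatisation, zerovalent palladium ionises 13 to a 1,1-dimethyl-π-allyl complex and tert-butoxide, the phenolate of 11 attacks the unsubstituted allyl terminus through C5 (ortho to O6, para to O8, the methyl-bearing carbon; O-allylation is reversible under the catalysis and C8a is shielded by its tertiary ether), and the chiral pocket of the ligand selects one face of the planar phenolate to set the C5 quaternary stereocenter.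

**Step 9**
Reactants: 14 (6S)-3-hydroxy-6-methyl-6-(3-methylbut-2-en-1-yl)-4-[(2-methylbut-3-yn-2-yl)oxy]-2-(3-phenylpropanoyl)cyclohexa-2,4-dien-1-one
Product: 17 (5S)-8-hydroxy-2,2,5-trimethyl-5-(3-methylbut-2-en-1-yl)-7-(3-phenylpropanoyl)-2H-chromen-6(5H)-one, via allenyl diketone 15 (not isolated), via oxatriene 16 (not isolated)
Conditions: degassed toluene, 100 °C, sealed tube, argon
Reagents that add atoms: none
Why: With C5 already sp3, O1–C8a=C4a–H of 14 is a propargyl vinyl ether (3-oxa-1,5-enyne), so a thermal [3,3] propargyl Claisen shift through a six-membered transition state bonds the alkyne terminus C4 to C4a and frees the C8a ketone (15), enolisation of the acidic C4a–H and a six-centre 1,5-hydrogen shift from the enol O–H to the central allene carbon C3 give the (Z)-1-oxatriene 16, and a disrotatory oxa-6π electrocyclisation returns the O1–C2 bond. The closest known reaction type is the thermal rearrangement of aryl and vinyl 1,1-dimethylpropargyl ethers to 2,2-dimethyl-2H-chromenes and 2H-pyrans, together with the Saucy–Marbet rearrangement of tertiary propargyl vinyl ethers. The pyran ring is the only ring closed: its one net new σ bond, C4–C4a, is made in the sigmatropic step, and the ring is completed by the 6π electrocyclisation of the cis-locked oxatriene. No new stereocenter remains (the C4a center of 15 is erased by enolisation) and C5 keeps its configuration because none of its bonds is broken. The step needs regioselectivity, secured because C4a is the only hydrogen-bearing sp2 carbon next to the O1-bearing C8a (C8 is fully substituted), and it needs to outrun a retro-Claisen of the C5 prenyl group that would racemise C5, secured because the shift no longer costs aromaticity and starts from a tertiary propargylic carbon, so about 100 °C should suffice.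

**Compound list**

1 | 4-methylbenzene-1,3-diol | Cc1ccc(O)cc1O | starting material
2 | 2,4-bis(methoxymethoxy)-1-methylbenzene | Cc1ccc(OCOC)cc1OCOC | intermediate
3 | N-methoxy-N-methyl-3-phenylpropanamide | CON(C)C(=O)CCc1ccccc1 | starting material
4 | [2,6-bis(methoxymethoxy)-3-methylphenyl]lithium | [Li]c1c(OCOC)ccc(C)c1OCOC | intermediate
5 | 1-[2,6-bis(methoxymethoxy)-3-methylphenyl]-3-phenylpropan-1-one | Cc1ccc(OCOC)c(C(=O)CCc2ccccc2)c1OCOC | intermediate
6 | 1-[3-bromo-2,6-bis(methoxymethoxy)-5-methylphenyl]-3-phenylpropan-1-one | Cc1cc(Br)c(OCOC)c(C(=O)CCc2ccccc2)c1OCOC | intermediate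
7 | 1-[2,6-bis(methoxymethoxy)-3-methyl-5-(4,4,5,5-tetramethyl-1,3,2-dioxaborolan-2-yl)phenyl]-3-phenylpropan-1-one | Cc1cc(B2OC(C)(C)C(C)(C)O2)c(OCOC)c(C(=O)CCc3ccccc3)c1OCOC | intermediate
8 | 1-[3-hydroxy-2,6-bis(methoxymethoxy)-5-methylphenyl]-3-phenylpropan-1-one | Cc1cc(O)c(OCOC)c(C(=O)CCc2ccccc2)c1OCOC | intermediate
9 | 3-chloro-3-methylbut-1-yne | CC(C)(Cl)C#C | starting material
10 | 1-[2,6-bis(methoxymethoxy)-3-methyl-5-[(2-methylbut-3-yn-2-yl)oxy]phenyl]-3-phenylpropan-1-one | Cc1cc(OC(C)(C)C#C)c(OCOC)c(C(=O)CCc2ccccc2)c1OCOC | intermediate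
11 | 1-[2,6-dihydroxy-3-methyl-5-[(2-methylbut-3-yn-2-yl)oxy]phenyl]-3-phenylpropan-1-one | Cc1cc(OC(C)(C)C#C)c(O)c(C(=O)CCc2ccccc2)c1O | intermediate
12 | 3-methylbut-2-en-1-ol | CC(C)=CCO | starting material
13 | tert-butyl 3-methylbut-2-en-1-yl carbonate | CC(C)=CCOC(=O)OC(C)(C)C | intermediate
14 | (6S)-3-hydroxy-6-methyl-6-(3-methylbut-2-en-1-yl)-4-[(2-methylbut-3-yn-2-yl)oxy]-2-(3-phenylpropanoyl)cyclohexa-2,4-dien-1-one | CC(C)=CC[C@]1(C)C(=O)C(C(=O)CCc2ccccc2)=C(O)C(OC(C)(C)C#C)=C1 | intermediate
15 | (6S)-3-hydroxy-6-methyl-5-(3-methylbuta-1,2-dien-1-yl)-6-(3-methylbut-2-en-1-yl)-2-(3-phenylpropanoyl)cyclohex-2-ene-1,4-dione, both C5 epimers | CC(C)=CC[C@]1(C)C(=O)C(C(=O)CCc2ccccc2)=C(O)C(=O)C1C=C=C(C)C | intermediate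
16 | (5Z,6S)-3-hydroxy-6-methyl-6-(3-methylbut-2-en-1-yl)-5-(3-methylbut-2-en-1-ylidene)-2-(3-phenylpropanoyl)cyclohex-2-ene-1,4-dione | CC(C)=CC[C@]1(C)C(=O)C(C(=O)CCc2ccccc2)=C(O)C(=O)/C1=C\C=C(C)C | intermediate
17 | (5S)-8-hydroxy-2,2,5-trimethyl-5-(3-methylbut-2-en-1-yl)-7-(3-phenylpropanoyl)-2H-chromen-6(5H)-one | CC(C)=CC[C@]1(C)C(=O)C(C(=O)CCc2ccccc2)=C(O)C2=C1C=CC(C)(C)O2 | target

**Step count and risks**

Total step count: 9. Longest linear sequence: 8 (steps 1 to 6, 8, 9); step 7 is a one-step side branch.

Steps most likely to fail: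

1. Step 8. Facial discrimination of the planar phenolate may be poor, O-prenylation may fail to revert to C-alkylation, or attack may occur at the branched allyl terminus. Fallback: starting from 11, racemic alkylative dearomatisation with 1-bromo-3-methylbut-2-ene in 5% aq. KOH at 0 °C (C-alkylation of the phenolate, known for acylated polyphenols) should give the racemic dienone F1. Resolution of F1 by preparative chromatography on a chiral stationary phase then delivers the (6S) enantiomer, and the route is rejoined at 14.

2. Step 9. Enantiomeric purity may erode through a reversible retro-Claisen shift of the C5 prenyl group at the temperature required, or the allenyl intermediate may be diverted (furan formation, oligomerisation). Fallback: starting from 10, the pyran is closed while the ring is still aromatic. The aryl propargyl ether rearrangement in xylene at 140 °C should give 1-[6,8-bis(methoxymethoxy)-2,2,5-trimethyl-2H-chromen-7-yl]-3-phenylpropan-1-one F2. Removal of the MOM groups (HCl, MeOH, 40 °C) gives 1-(6,8-dihydroxy-2,2,5-trimethyl-2H-chromen-7-yl)-3-phenylpropan-1-one F3. The conditions of step 8 applied to F3 with 13 then set C5 at room temperature as the last operation, and the route is rejoined at 17. This order also spares the propargyl ether the acid of step 6.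

3. Step 4. Borylation next to the ortho OMOM group may be slow, protodeboronation may compete, or the enolisable ketone may enter palladium-enolate side reactions. Fallback: the oxygen is introduced before the ketone, starting from 2. Bromination (NBS, MeCN) should give 1-bromo-2,4-bis(methoxymethoxy)-5-methylbenzene F4. Palladium-catalysed hydroxylation (Pd2(dba)3, tBuXPhos, KOH, 1,4-dioxane/H2O, 100 °C; no ketone present) gives 2,4-bis(methoxymethoxy)-5-methylphenol F5. Silylation (TIPSCl, imidazole, DMF) gives [2,4-bis(methoxymethoxy)-5-methylphenoxy]tri(propan-2-yl)silane F6. Directed ortho-lithiation between the two OMOM groups (n-BuLi, TMEDA, THF, 0 °C) gives the aryllithium F7, which is acylated with 3 to the silyl ether ketone F8. Bu4NF in THF then frees the phenol, and the route is rejoined at 8.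

**Further compounds**

F1 | step 8 | racemic 3-hydroxy-6-methyl-6-(3-methylbut-2-en-1-yl)-4-[(2-methylbut-3-yn-2-yl)oxy]-2-(3-phenylpropanoyl)cyclohexa-2,4-dien-1-one | CC(C)=CCC1(C)C(=O)C(C(=O)CCc2ccccc2)=C(O)C(OC(C)(C)C#C)=C1
F2 | step 9 | 1-[6,8-bis(methoxymethoxy)-2,2,5-trimethyl-2H-chromen-7-yl]-3-phenylpropan-1-one | Cc1c(OCOC)c(C(=O)CCc2ccccc2)c(OCOC)c2OC(C)(C)C=Cc12
F3 | step 9 | 1-(6,8-dihydroxy-2,2,5-trimethyl-2H-chromen-7-yl)-3-phenylpropan-1-one | Cc1c(O)c(C(=O)CCc2ccccc2)c(O)c2OC(C)(C)C=Cc12
F4 | step 4 | 1-bromo-2,4-bis(methoxymethoxy)-5-methylbenzene | Cc1cc(Br)c(OCOC)cc1OCOC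
F5 | step 4 | 2,4-bis(methoxymethoxy)-5-methylphenol | Cc1cc(O)c(OCOC)cc1OCOC
F6 | step 4 | [2,4-bis(methoxymethoxy)-5-methylphenoxy]tri(propan-2-yl)silane | Cc1cc(O[Si](C(C)C)(C(C)C)C(C)C)c(OCOC)cc1OCOC
F7 | step 4 | {2,6-bis(methoxymethoxy)-3-methyl-5-[tri(propan-2-yl)silyloxy]phenyl}lithium | [Li]c1c(OCOC)c(C)cc(O[Si](C(C)C)(C(C)C)C(C)C)c1OCOC
F8 | step 4 | 1-{2,6-bis(methoxymethoxy)-3-methyl-5-[tri(propan-2-yl)silyloxy]phenyl}-3-phenylpropan-1-one | Cc1cc(O[Si](C(C)C)(C(C)C)C(C)C)c(OCOC)c(C(=O)CCc2ccccc2)c1OCOC
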